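**Retrosynthetic overview**
- Target ⇒ phenol desilylation, C8 angelate by a mixed anhydride, enzymatic reduction of a C8 ketone, and C4 aroylation of a bicyclic hydroxy-enone.
- Seven-membered ring (formed second) ⇒ ring-closing metathesis of a vinyl carbinol and a methallyl carbinol held trans on a cyclopentane; the C4 carbinol comes from an allylboration and the C8 oxygen from a Weinreb amide.
- Five-membered ring (formed first) ⇒ ring-closing metathesis of an allyl and a 1-isopropylvinyl group; the tertiary carbinol comes from hydroxyl-directed epoxidation and hydride opening.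
- Quaternary carbon ⇒ methylation then allylation of a β-alkenyl-γ-butyrolactone, whose single stereocenter comes from a rhodium/(R)-BINAP conjugate addition of an alkenylboronate to furan-2(5H)-one.

Assumption: reagent solutions (LiN(iPr)2, Grignard reagents, AlMe3, (−)-Ipc2BOMe) and a ketoreductase screening panel are bought; bicyclic compounds use the octahydroazulene locants of the target.

Step 1
Reactants: 1 3-methylbutan-2-one
Product: 2 3-methylbut-1-en-2-yl trifluoromethanesulfonate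
Conditions: LiN(iPr)2, THF, −78 °C; PhNTf2, −78 to 0 °C
Reagents that add atoms: N-phenylbis(trifluoromethanesulfonimide), O=S(=O)(N(c1ccccc1)S(=O)(=O)C(F)(F)F)C(F)(F)F
Why: Kinetic deprotonation occurs at the methyl group and O-triflation of the enolate gives the terminal enol triflate (enolate trapping).

Step 2
Reactants: 2 3-methylbut-1-en-2-yl trifluoromethanesulfonate
Product: 3 4,4,5,5-tetramethyl-2-(3-methylbut-1-en-2-yl)-1,3,2-dioxaborolane
Conditions: bis(pinacolato)diboron, PdCl2(PPh3)2 (3 mol%), PPh3, KOPh, toluene, 50 °C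
Reagents that add atoms: bis(pinacolato)diboron, CC1(C)OB(OC1(C)C)B1OC(C)(C)C(C)(C)O1
Why: Miyaura borylation of a 1-alkenyl triflate is a standard palladium-catalysed C–B coupling that keeps the alkene position.

Step 3
Reactants: 3 4,4,5,5-tetramethyl-2-(3-methylbut-1-en-2-yl)-1,3,2-dioxaborolane; 4 furan-2(5H)-one
Product: 5 (4R)-4-(3-methylbut-1-en-2-yl)dihydrofuran-2(3H)-one
Conditions: [Rh(OH)(cod)]2 (2.5 mol%), (R)-BINAP (5.5 mol%), dioxane/H2O 10:1, 50 °C
Reagents that add atoms: none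
Why: Hayashi–Miyaura asymmetric conjugate addition, in which the (R)-BINAP–rhodium alkenyl species adds to one face of the achiral butenolide and so sets the first stereocenter (4R) by catalyst control.

Step 4
Reactants: 5 (4R)-4-(3-methylbut-1-en-2-yl)dihydrofuran-2(3H)-one
Product: 6 (3S,4R)-3-methyl-4-(3-methylbut-1-en-2-yl)dihydrofuran-2(3H)-one
Conditions: LiN(iPr)2, THF, −78 °C; MeI, −78 to −40 °C
Reagents that add atoms: iodomethane, CI
Why: Lactone enolate alkylation, with methyl entering trans to the C4 alkenyl group; this center is planarised again in step 5, so its ratio does not matter.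

Step 5
Reactants: 6 (3S,4R)-3-methyl-4-(3-methylbut-1-en-2-yl)dihydrofuran-2(3H)-one
Product: 7 (3S,4S)-3-methyl-4-(3-methylbut-1-en-2-yl)-3-(prop-2-en-1-yl)dihydrofuran-2(3H)-one
Conditions: LiN(iPr)2, THF/DMPU, −78 °C; allyl bromide, −78 to −20 °C
Reagents that add atoms: allyl bromide, C=CCBr
Why: Second enolate alkylation, where allyl bromide attacks the enolate face anti to the bulky C4 alkenyl group and so sets the quaternary center with allyl trans and methyl cis to that group.

Step 6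
Reactants: 7 (3S,4S)-3-methyl-4-(3-methylbut-1-en-2-yl)-3-(prop-2-en-1-yl)dihydrofuran-2(3H)-one
Product: 8 (2S,3S)-3-(hydroxymethyl)-N-methoxy-N,2,5-trimethyl-4-methylidene-2-(prop-2-en-1-yl)hexanamide
Conditions: Me(MeO)NH·HCl, AlMe3, CH2Cl2, 0 °C to rt; crude product used at once
Reagents that add atoms: N,O-dimethylhydroxylamine hydrochloride, CNOC.Cl
Why: Weinreb aminolysis of the lactone with an aluminium amide opens the ring without touching either stereocenter and leaves the two termini differentiated as amide and primary alcohol.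

Step 7
Reactants: 8 (2S,3S)-3-(hydroxymethyl)-N-methoxy-N,2,5-trimethyl-4-methylidene-2-(prop-2-en-1-yl)hexanamide
Product: 9 (1S,2S)-2-(hydroxymethyl)-N-methoxy-N,1-dimethyl-3-(propan-2-yl)cyclopent-3-ene-1-carboxamide
Conditions: second-generation Grubbs catalyst (5 mol%), CH2Cl2, 40 °C
Reagents that add atoms: none
Why: Ring-closing metathesis of a terminal with a 1,1-disubstituted alkene closes the five-membered ring, and the trans arrangement of amide and CH2OH then blocks relactonisation.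

Step 8
Reactants: 9 (1S,2S)-2-(hydroxymethyl)-N-methoxy-N,1-dimethyl-3-(propan-2-yl)cyclopent-3-ene-1-carboxamide
Product: 10 (1R,2S,3S,5S)-2-(hydroxymethyl)-N-methoxy-N,3-dimethyl-1-(propan-2-yl)-6-oxabicyclo[3.1.0]hexane-3-carboxamide
Conditions: VO(acac)2 (5 mol%), t-BuOOH, CH2Cl2, 0 °C to rt
Reagents that add atoms: tert-butyl hydroperoxide, CC(C)(C)OO
Why: Hydroxyl-directed vanadium-catalysed epoxidation, in which the homoallylic CH2OH delivers oxygen to its own face of the ring alkene and so fixes the later tertiary C–O bond cis to that side chain.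

Step 9
Reactants: 10 (1R,2S,3S,5S)-2-(hydroxymethyl)-N-methoxy-N,3-dimethyl-1-(propan-2-yl)-6-oxabicyclo[3.1.0]hexane-3-carboxamide
Product: 11 (1R,2R,3S,5S)-2-formyl-N-methoxy-N,3-dimethyl-1-(propan-2-yl)-6-oxabicyclo[3.1.0]hexane-3-carboxamide
Conditions: Dess–Martin periodinane, pyridine, CH2Cl2, 0 °C; crude aldehyde used cold
Reagents that add atoms: none
Why: Dess–Martin oxidation under buffered, non-basic conditions gives the aldehyde without epimerising the α-carbon or opening the epoxide.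

Step 10
Reactants: 11 (1R,2R,3S,5S)-2-formyl-N-methoxy-N,3-dimethyl-1-(propan-2-yl)-6-oxabicyclo[3.1.0]hexane-3-carboxamide
Product: 12 (1R,2S,3S,5S)-2-[(1S)-1-hydroxy-3-methylbut-3-en-1-yl]-N-methoxy-N,3-dimethyl-1-(propan-2-yl)-6-oxabicyclo[3.1.0]hexane-3-carboxamide
Conditions: (−)-Ipc2BOMe, CH2=C(CH3)CH2MgCl, Et2O, −78 °C to rt; then 11, −78 °C; HOCH2CH2NH2 work-up
Reagents that add atoms: 2-methylallylmagnesium chloride, CC(=C)C[Mg]Cl
Why: Brown allylboration through a chair transition state, where the isopinocampheyl groups select the aldehyde face and set the (S)-carbinol by reagent control.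

Step 11
Reactants: 12 (1R,2S,3S,5S)-2-[(1S)-1-hydroxy-3-methylbut-3-en-1-yl]-N-methoxy-N,3-dimethyl-1-(propan-2-yl)-6-oxabicyclo[3.1.0]hexane-3-carboxamide
Product: 13 (1S,2S,3R)-3-hydroxy-2-[(1S)-1-hydroxy-3-methylbut-3-en-1-yl]-1-methyl-3-(propan-2-yl)cyclopentane-1-carbaldehyde
Conditions: LiAlH4, THF, 0 °C to rt; Rochelle salt work-up
Reagents that add atoms: none
Why: Hydride opens the epoxide by SN2 attack at the less substituted carbon, so the tertiary C–O bond keeps its configuration, while the Weinreb amide stops at the aldehyde through its stable chelate.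

Step 12
Reactants: 13 (1S,2S,3R)-3-hydroxy-2-[(1S)-1-hydroxy-3-methylbut-3-en-1-yl]-1-methyl-3-(propan-2-yl)cyclopentane-1-carbaldehyde
Product: 14 (1R,2S,3S)-2-[(1S)-1-hydroxy-3-methylbut-3-en-1-yl]-3-(1-hydroxyprop-2-en-1-yl)-3-methyl-1-(propan-2-yl)cyclopentan-1-ol (both epimers at the new carbinol)
Conditions: CH2=CHMgBr (4 equiv), THF, −78 to 0 °C
Reagents that add atoms: vinylmagnesium bromide, C=C[Mg]Br
Why: Grignard addition to the non-enolisable neopentyl aldehyde; the new carbinol needs no control because it is oxidised in step 14 and reset in step 17.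

Step 13
Reactants: 14 (1R,2S,3S)-2-[(1S)-1-hydroxy-3-methylbut-3-en-1-yl]-3-(1-hydroxyprop-2-en-1-yl)-3-methyl-1-(propan-2-yl)cyclopentan-1-ol
Product: 15 (3R,3aS,4S,8aS)-6,8a-dimethyl-3-(propan-2-yl)-1,2,3,3a,4,5,8,8a-octahydroazulene-3,4,8-triol (both C8 epimers)
Conditions: second-generation Hoveyda–Grubbs catalyst (10 mol%), 1,4-benzoquinone (20 mol%), toluene, 80 °C
Reagents that add atoms: none
Why: Ring-closing metathesis of the vinyl carbinol with the methallyl group closes the trans-fused seven-membered ring and places the trisubstituted alkene at C6–C7.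

Step 14
Reactants: 15 (3R,3aS,4S,8aS)-6,8a-dimethyl-3-(propan-2-yl)-1,2,3,3a,4,5,8,8a-octahydroazulene-3,4,8-triol
Product: 16 (3R,3aS,4S,8aS)-3,4-dihydroxy-6,8a-dimethyl-3-(propan-2-yl)-2,3,3a,4,5,8a-hexahydroazulen-8(1H)-one
Conditions: MnO2 (activated, excess), CH2Cl2, rt
Reagents that add atoms: none
Why: Chemoselective allylic oxidation converts both C8 epimers into one enone and leaves the non-allylic secondary and the tertiary alcohol alone.

Step 15
Reactants: 17 4-hydroxybenzoic acid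
Product: 19 4-[(tert-butyldimethylsilyl)oxy]benzoic acid, via silyl ester 18 (not isolated)
Conditions: t-BuMe2SiCl (2.5 equiv), imidazole, DMF, rt; then AcOH/THF/H2O, rt
Reagents that add atoms: tert-butyldimethylsilyl chloride, CC(C)(C)[Si](C)(C)Cl
Why: Double silylation followed by selective hydrolysis of the far more labile silyl ester leaves the aryl silyl ether in place (protecting-group chemistry).

Step 16
Reactants: 16 (3R,3aS,4S,8aS)-3,4-dihydroxy-6,8a-dimethyl-3-(propan-2-yl)-2,3,3a,4,5,8a-hexahydroazulen-8(1H)-one; 19 4-[(tert-butyldimethylsilyl)oxy]benzoic acid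
Product: 20 (3R,3aS,4S,8aS)-3-hydroxy-6,8a-dimethyl-8-oxo-3-(propan-2-yl)-1,2,3,3a,4,5,8,8a-octahydroazulen-4-yl 4-[(tert-butyldimethylsilyl)oxy]benzoate
Conditions: EDC·HCl, DMAP (cat.), CH2Cl2, rt
Reagents that add atoms: none
Why: Steglich esterification acylates the only secondary hydroxyl, since the tertiary alcohol is inert and C8 is still a ketone.

Step 17
Reactants: 20 (3R,3aS,4S,8aS)-3-hydroxy-6,8a-dimethyl-8-oxo-3-(propan-2-yl)-1,2,3,3a,4,5,8,8a-octahydroazulen-4-yl 4-[(tert-butyldimethylsilyl)oxy]benzoate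
Product: 21 (3R,3aS,4S,8S,8aS)-3,8-dihydroxy-6,8a-dimethyl-3-(propan-2-yl)-1,2,3,3a,4,5,8,8a-octahydroazulen-4-yl 4-[(tert-butyldimethylsilyl)oxy]benzoate
Conditions: ketoreductase (KRED, NADPH-dependent alcohol dehydrogenase), NADP+ (cat.), i-PrOH (10 vol%), phosphate buffer pH 7.0, DMSO (10 vol%), 30 °C
Reagents that add atoms: none
Why: Biocatalytic 1,2-reduction of the enone, in which an (S)-selective ketoreductase transfers hydride from NADPH to the carbonyl face anti to the angular methyl group and sets C8 as S by enzyme control.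

Step 18
Reactants: 21 (3R,3aS,4S,8S,8aS)-3,8-dihydroxy-6,8a-dimethyl-3-(propan-2-yl)-1,2,3,3a,4,5,8,8a-octahydroazulen-4-yl 4-[(tert-butyldimethylsilyl)oxy]benzoate; 22 (Z)-2-methylbut-2-enoic acid (angelic acid)
Product: 24 (3R,3aS,4S,8S,8aS)-3-hydroxy-6,8a-dimethyl-8-{[(2Z)-2-methylbut-2-enoyl]oxy}-3-(propan-2-yl)-1,2,3,3a,4,5,8,8a-octahydroazulen-4-yl 4-[(tert-butyldimethylsilyl)oxy]benzoate, via mixed anhydride 23 (not isolated)
Conditions: 2,4,6-trichlorobenzoyl chloride, Et3N, toluene, rt; then 21, 80 °C (no DMAP)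
Reagents that add atoms: none
Why: Yamaguchi-type mixed-anhydride esterification run without a nucleophilic catalyst acylates the hindered allylic alcohol while keeping the Z geometry of the angelate.

Step 19
Reactants: 24 (3R,3aS,4S,8S,8aS)-3-hydroxy-6,8a-dimethyl-8-{[(2Z)-2-methylbut-2-enoyl]oxy}-3-(propan-2-yl)-1,2,3,3a,4,5,8,8a-octahydroazulen-4-yl 4-[(tert-butyldimethylsilyl)oxy]benzoate
Product: 25 (3R,3aS,4S,8S,8aS)-3-hydroxy-6,8a-dimethyl-8-{[(2Z)-2-methylbut-2-enoyl]oxy}-3-(propan-2-yl)-1,2,3,3a,4,5,8,8a-octahydroazulen-4-yl 4-hydroxybenzoate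
Conditions: Bu4NF, AcOH (1:1), THF, 0 °C
Reagents that add atoms: none
Why: Buffered fluoride desilylation cleaves the aryl silyl ether within minutes and leaves both esters, the alkenes and the tertiary alcohol untouched.

**Compound list**
1 | 3-methylbutan-2-one | CC(=O)C(C)C | starting material
2 | 3-methylbut-1-en-2-yl trifluoromethanesulfonate | C=C(OS(=O)(=O)C(F)(F)F)C(C)C | intermediate
3 | 4,4,5,5-tetramethyl-2-(3-methylbut-1-en-2-yl)-1,3,2-dioxaborolane | C=C(B1OC(C)(C)C(C)(C)O1)C(C)C | intermediate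
4 | furan-2(5H)-one | O=C1C=CCO1 | starting material
5 | (4R)-4-(3-methylbut-1-en-2-yl)dihydrofuran-2(3H)-one | O=C1C[C@@H](CO1)C(=C)C(C)C | intermediate
6 | (3S,4R)-3-methyl-4-(3-methylbut-1-en-2-yl)dihydrofuran-2(3H)-one | O=C1[C@@H](C)[C@@H](CO1)C(=C)C(C)C | intermediate
7 | (3S,4S)-3-methyl-4-(3-methylbut-1-en-2-yl)-3-(prop-2-en-1-yl)dihydrofuran-2(3H)-one | O=C1[C@@](C)(CC=C)[C@@H](CO1)C(=C)C(C)C | intermediate
8 | (2S,3S)-3-(hydroxymethyl)-N-methoxy-N,2,5-trimethyl-4-methylidene-2-(prop-2-en-1-yl)hexanamide | CON(C)C(=O)[C@@](C)(CC=C)[C@@H](CO)C(=C)C(C)C | intermediate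
9 | (1S,2S)-2-(hydroxymethyl)-N-methoxy-N,1-dimethyl-3-(propan-2-yl)cyclopent-3-ene-1-carboxamide | CON(C)C(=O)[C@@]1(C)CC=C(C(C)C)[C@@H]1CO | intermediate
10 | (1R,2S,3S,5S)-2-(hydroxymethyl)-N-methoxy-N,3-dimethyl-1-(propan-2-yl)-6-oxabicyclo[3.1.0]hexane-3-carboxamide | CON(C)C(=O)[C@@]1(C)C[C@@H]2O[C@]2(C(C)C)[C@@H]1CO | intermediate
11 | (1R,2R,3S,5S)-2-formyl-N-methoxy-N,3-dimethyl-1-(propan-2-yl)-6-oxabicyclo[3.1.0]hexane-3-carboxamide | CON(C)C(=O)[C@@]1(C)C[C@@H]2O[C@]2(C(C)C)[C@@H]1C=O | intermediate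
12 | (1R,2S,3S,5S)-2-[(1S)-1-hydroxy-3-methylbut-3-en-1-yl]-N-methoxy-N,3-dimethyl-1-(propan-2-yl)-6-oxabicyclo[3.1.0]hexane-3-carboxamide | CON(C)C(=O)[C@@]1(C)C[C@@H]2O[C@]2(C(C)C)[C@@H]1[C@@H](O)CC(C)=C | intermediate
13 | (1S,2S,3R)-3-hydroxy-2-[(1S)-1-hydroxy-3-methylbut-3-en-1-yl]-1-methyl-3-(propan-2-yl)cyclopentane-1-carbaldehyde | O=C[C@@]1(C)CC[C@@](O)(C(C)C)[C@@H]1[C@@H](O)CC(C)=C | intermediate
14 | (1R,2S,3S)-2-[(1S)-1-hydroxy-3-methylbut-3-en-1-yl]-3-(1-hydroxyprop-2-en-1-yl)-3-methyl-1-(propan-2-yl)cyclopentan-1-ol, both epimers at the vinyl carbinol | C=CC(O)[C@@]1(C)CC[C@@](O)(C(C)C)[C@@H]1[C@@H](O)CC(C)=C | intermediate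
15 | (3R,3aS,4S,8aS)-6,8a-dimethyl-3-(propan-2-yl)-1,2,3,3a,4,5,8,8a-octahydroazulene-3,4,8-triol, both C8 epimers | OC1C=C(C)C[C@H](O)[C@@H]2[C@]1(C)CC[C@@]2(O)C(C)C | intermediate
16 | (3R,3aS,4S,8aS)-3,4-dihydroxy-6,8a-dimethyl-3-(propan-2-yl)-2,3,3a,4,5,8a-hexahydroazulen-8(1H)-one | O=C1C=C(C)C[C@H](O)[C@@H]2[C@]1(C)CC[C@@]2(O)C(C)C | intermediate
17 | 4-hydroxybenzoic acid | OC(=O)c1ccc(O)cc1 | starting material
18 | tert-butyldimethylsilyl 4-[(tert-butyldimethylsilyl)oxy]benzoate | CC(C)(C)[Si](C)(C)OC(=O)c1ccc(O[Si](C)(C)C(C)(C)C)cc1 | intermediate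
19 | 4-[(tert-butyldimethylsilyl)oxy]benzoic acid | CC(C)(C)[Si](C)(C)Oc1ccc(cc1)C(=O)O | intermediate
20 | (3R,3aS,4S,8aS)-3-hydroxy-6,8a-dimethyl-8-oxo-3-(propan-2-yl)-1,2,3,3a,4,5,8,8a-octahydroazulen-4-yl 4-[(tert-butyldimethylsilyl)oxy]benzoate | O=C1C=C(C)C[C@H](OC(=O)c3ccc(O[Si](C)(C)C(C)(C)C)cc3)[C@@H]2[C@]1(C)CC[C@@]2(O)C(C)C | intermediate
21 | (3R,3aS,4S,8S,8aS)-3,8-dihydroxy-6,8a-dimethyl-3-(propan-2-yl)-1,2,3,3a,4,5,8,8a-octahydroazulen-4-yl 4-[(tert-butyldimethylsilyl)oxy]benzoate | O[C@H]1C=C(C)C[C@H](OC(=O)c3ccc(O[Si](C)(C)C(C)(C)C)cc3)[C@@H]2[C@]1(C)CC[C@@]2(O)C(C)C | intermediate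
22 | (Z)-2-methylbut-2-enoic acid (angelic acid) | C/C=C(/C)C(=O)O | starting material
23 | (Z)-2-methylbut-2-enoic 2,4,6-trichlorobenzoic anhydride | C/C=C(/C)C(=O)OC(=O)c1c(Cl)cc(Cl)cc1Cl | intermediate
24 | (3R,3aS,4S,8S,8aS)-3-hydroxy-6,8a-dimethyl-8-{[(2Z)-2-methylbut-2-enoyl]oxy}-3-(propan-2-yl)-1,2,3,3a,4,5,8,8a-octahydroazulen-4-yl 4-[(tert-butyldimethylsilyl)oxy]benzoate | C/C=C(/C)C(=O)O[C@H]1C=C(C)C[C@H](OC(=O)c3ccc(O[Si](C)(C)C(C)(C)C)cc3)[C@@H]2[C@]1(C)CC[C@@]2(O)C(C)C | intermediate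
25 | (3R,3aS,4S,8S,8aS)-3-hydroxy-6,8a-dimethyl-8-{[(2Z)-2-methylbut-2-enoyl]oxy}-3-(propan-2-yl)-1,2,3,3a,4,5,8,8a-octahydroazulen-4-yl 4-hydroxybenzoate | C/C=C(/C)C(=O)O[C@H]1C=C(C)C[C@H](OC(=O)c2ccc(O)cc2)[C@@H]2[C@]1(C)CC[C@@]2(O)C(C)C | target

**Step count and weak points**
Total steps: 19. Longest linear sequence: 18 steps (steps 1 to 14 and 16 to 19); step 15 is the only side branch.

Step 3 is the first weak point: the boronate is a hindered 1,1-disubstituted alkenyl donor and the butenolide is a sluggish acceptor. The fallback reverses the polarity of the bond construction and sets out from 4. A copper-catalysed enantioselective conjugate borylation (CuCl, NaOtBu, a Josiphos-type ferrocenyl diphosphine, bis(pinacolato)diboron, MeOH, THF) gives (R)-4-(4,4,5,5-tetramethyl-1,3,2-dioxaborolan-2-yl)dihydrofuran-2(3H)-one F1. Its secondary C–B bond is then joined to the enol triflate 2 in a stereospecific Suzuki–Miyaura coupling (Pd(OAc)2, RuPhos, K2CO3, toluene/H2O, 80 °C). This coupling is expected to run with inversion at carbon because the lactone carbonyl binds boron during transmetalation, and the route is rejoined at 5.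

Step 17 is the second weak point: the ketone is flanked by a quaternary carbon and a β-methyl enone, so a panel enzyme may not accept it. The fallback gives up enzyme control for substrate control and sets out from 20. A Luche reduction (NaBH4, CeCl3·7H2O, MeOH, −78 °C) should deliver hydride to the carbonyl face anti to the angular methyl group, which is the same face the enzyme is meant to use. It comes back to the route at 21, and no new compound is made (F0).

Step 18 is the third weak point: the alcohol is secondary, allylic and next to a quaternary carbon, and forcing the acylation risks Z to E isomerisation of the angelate. The fallback builds the Z alkene after the ester bond and sets out from 21. Acylation with 2-[bis(2,2,2-trifluoroethoxy)phosphoryl]propanoic acid (2,4,6-trichlorobenzoyl chloride, Et3N, DMAP, toluene; this acid cannot isomerise, so DMAP and heat are allowed) gives (3R,3aS,4S,8S,8aS)-8-({2-[bis(2,2,2-trifluoroethoxy)phosphoryl]propanoyl}oxy)-3-hydroxy-6,8a-dimethyl-3-(propan-2-yl)-1,2,3,3a,4,5,8,8a-octahydroazulen-4-yl 4-[(tert-butyldimethylsilyl)oxy]benzoate F2. A Still–Gennari olefination with acetaldehyde (KN(SiMe3)2, 18-crown-6, THF, −78 °C) then forms the (Z)-2-methylbut-2-enoate in place, and the route is rejoined at 24.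

**Further compounds**
F1 | step 3 | (R)-4-(4,4,5,5-tetramethyl-1,3,2-dioxaborolan-2-yl)dihydrofuran-2(3H)-one | O=C1C[C@H](CO1)B1OC(C)(C)C(C)(C)O1
F0 | step 17 | none | none
F2 | step 18 | (3R,3aS,4S,8S,8aS)-8-({2-[bis(2,2,2-trifluoroethoxy)phosphoryl]propanoyl}oxy)-3-hydroxy-6,8a-dimethyl-3-(propan-2-yl)-1,2,3,3a,4,5,8,8a-octahydroazulen-4-yl 4-[(tert-butyldimethylsilyl)oxy]benzoate | CC(C(=O)O[C@H]1C=C(C)C[C@H](OC(=O)c3ccc(O[Si](C)(C)C(C)(C)C)cc3)[C@@H]2[C@]1(C)CC[C@@]2(O)C(C)C)P(=O)(OCC(F)(F)F)OCC(F)(F)F
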